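The runs stem from a simulated flask for substances that don't exist.

4 questions stand on 5 flasks of solid substrate E, which by the list of suspects dissolves to L, meets reagent J and passes through G to product X with by-product D.

| flask | E | J | remark | time |
|---|---|---|---|---|
| zeta | 5 mM | 3.4 mM | run made earlier |  |
| Thursday's | 20 mM | 5.00 mM |  | 3.0 min |
| Tuesday's | 5.0 mM | 5.00 mM |  | 3.0 min |
| Saturday's | 1.5 mM | 5.00 mM |  | 3.0 min |
| Monday's | 8.0 mM | 5.00 mM |  | 3.0 min |
| Friday's | 10 mM | 5.00 mM |  | 3.0 min |

zeta run (percent of the E charged)

| time / s | X / % | E / % |
|---|---|---|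
| 10.0 | 0 | 90.7 |
| 20.0 | 1.6 | 83.9 |
| 30.0 | 5.6 | 76.3 |
| 40.0 | 6.0 | 70.2 |
| 50.0 | 11.2 | 67.4 |
| 60.0 | 11.3 | 63.2 |

(each reading ± 1 percentage point)

- the flasks by amount of X, in percent of the E charged, highest first, at 3.0 min (Thursday's / Tuesday's / Saturday's / Monday's / Friday's)
- the same order at 12 min (Thursday's / Tuesday's / Saturday's / Monday's / Friday's)
- the amount of X, in percent of the E charged of the flask you put first, at 3.0 min
- the amount of X, in percent of the E charged of the flask you put last, at 3.0 min

- given per volume of solution although it is solid: E
- on the list of suspects stand: E <-> L; G <-> X + D; D -> Q; L + J <-> G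
- at the start none of E is in solution
- what has only dissolved of E counts as not reacted

In the zeta run E loses 9.3 percentage points up to the first reading but 4.2 points between the last two, equally spaced, readings. At the last reading E lost minus X stands at 1.28 mM, as L and G together. We take L as steady while solid stands, which makes the loss of J pseudo-first-order. The gain in X from the second reading to the last, over the J charge less the last X (G not counted), reads κ = 0.00428 /s, with the scatter of 1 point on each reading. We work with the J left, exp(−κt), which is 46.3% at 3.0 min. The J charge times the fraction gone gives 2.68 mM, our clock amount C: the X, in mM, made by that time while solid stands.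

Turn E first. C ignores the E charge, so we reckon X as C over E: 13.4% for Thursday's, 26.8% for Friday's, 33.6% for Monday's and 53.7% for Tuesday's. Saturday's charge is smaller than C, so there we count the E left. By our reckoning, at the opening rate of 0.0465 mM/s it dissolves in 32.3 s, then L falls at 0.0168 /s with J held at its charge, which leaves 8.39% and gives 91.6% X.

Turn J: C follows the charge, and the zeta run's 3.4 mM would give 1.83 mM. Turn time: at 12 min our J left, with solid standing, is 4.59%, so our order stands, with Thursday's at 23.9% and Tuesday's at 95.4%.

The forecast gives Saturday's > Tuesday's > Monday's > Friday's > Thursday's at 3.0 min and Saturday's > Tuesday's > Monday's > Friday's > Thursday's at 12 min, with 80% (60% to 93%) on top and 15% (10% to 21%) last. It says “A small charge dissolves fully and converts nearly completely”. Our order agrees, but our top of 91.6% is higher and our low of 13.4% lower.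

The flasks come in Saturday's > Tuesday's > Monday's > Friday's > Thursday's at 3.0 min and Saturday's > Tuesday's > Monday's > Friday's > Thursday's at 12 min, with 96.6% for Saturday's and 15.2% for Thursday's at 3.0 min. The forecast's top stands 17 points under.

E ⇌ L, rate k1*(cs1 - [L]) while solid is left; crystals form when [L] > cs1 (solubility = 1.60 mM, k = 0.0331 /s); G ⇌ X + D (K = 0.0140 M, k = 0.0758 /s); D → Q (k = 0.237 /s); L + J ⇌ G (K = 244 /M, k = 10.7 /M/s) At 3.0 min Tuesday's holds 3.05 mM of X and Thursday's 3.05 mM, against our C of 2.68 mM. The neighbour of Saturday's with 2.6 mM of E lies under C, so we count what is left there: 12.5%, hence 87.5% X. That neighbour shows 90.9% X, with E at 0% and 9.13% left as L and G.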